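Ring A is built last instead of being bought. Its pattern (acyl at C1', oxygen at C2', prenyl at C3', oxygen at C4', hydrogen at C5' and C6') is that of a 2-prenylcyclohexane-1,3-dione bis(silyl enol ether) fused onto a terminal ynone. One thermal operation forms C1'–C2' and C5'–C6' by [4+2] cycloaddition and then aromatises ring A by expelling 2-methylpropene, so both phenol oxygens and the prenyl group arrive in place. The ynone partner is the ethynyl ketone of per-silylated (R)-danshensu, which supplies the only stereocenter (C2, R) from the chiral pool; the diene comes from dimedone. All five hydroxyls travel as silyl ethers, so one fluoride treatment finishes the synthesis.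

Key step: step 7

Remark on the chemistry: ring A is numbered C1'–C6' from the carbon that bears the ketone, and the chain is C1 (C=O), C2 (carbinol, R) and C3 (benzylic CH2); tert-butyldimethylsilyl (TBS) ethers are assumed for the three danshensu hydroxyls and trimethylsilyl ethers for O2' and O4', because an acetal on the C2 oxygen would need acid strong enough to close the C3' prenyl group onto a neighbouring phenol.

Step 1
Reactants: 1 sodium danshensu, sodium (2R)-3-(3,4-dihydroxyphenyl)-2-hydroxypropanoate
Product: 2 (2R)-3-(3,4-dihydroxyphenyl)-2-hydroxy-N-methoxy-N-methylpropanamide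
Conditions: MeNH(OMe)·HCl (1.3 equiv), DIC (1.2 equiv), HOBt (1.2 equiv), DMF, 0 °C → rt, Ar
Reagents that add atoms: N,O-dimethylhydroxylamine hydrochloride, CNOC.Cl
Why: Carbodiimide/HOBt amide coupling in which the sodium carboxylate itself frees the hydroxylamine from its salt, the α-effect nitrogen should outrun the phenolic and secondary hydroxyls for the activated acid, and the R configuration at C2 is kept because a free α-hydroxy acid has no azlactone pathway for racemisation.

Step 2
Reactants: 2 (2R)-3-(3,4-dihydroxyphenyl)-2-hydroxy-N-methoxy-N-methylpropanamide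
Product: 3 (2R)-2-(tert-butyldimethylsilyloxy)-3-[3,4-bis(tert-butyldimethylsilyloxy)phenyl]-N-methoxy-N-methylpropanamide
Conditions: TBSCl (4 equiv), imidazole (8 equiv), DMAP (cat.), DMF, rt → 40 °C
Reagents that add atoms: tert-butyldimethylsilyl chloride, CC(C)(C)[Si](C)(C)Cl
Why: Imidazole-promoted O-silylation should cover both phenols quickly and the more hindered C2 hydroxyl on gentle warming, in a medium too weakly basic to enolise the amide, so C2 stays R.

Step 3
Reactants: 3 (2R)-2-(tert-butyldimethylsilyloxy)-3-[3,4-bis(tert-butyldimethylsilyloxy)phenyl]-N-methoxy-N-methylpropanamide; 4 ethynylmagnesium bromide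
Product: 6 (4R)-4-(tert-butyldimethylsilyloxy)-5-[3,4-bis(tert-butyldimethylsilyloxy)phenyl]pent-1-yn-3-one, via bromomagnesium hemiaminal chelate 5 (not isolated)
Conditions: HC≡CMgBr (0.5 M in THF, 3 equiv), THF, −20 °C → rt; cannulate into cold 1 M aq. NaHSO4/Et2O
Reagents that add atoms: none
Why: Weinreb ketone synthesis in which chelate 5 holds the tetrahedral adduct until work-up so that only one alkynyl group adds, the weakly basic acetylide leaves the C–H at the stereocenter alone so the R configuration is kept, and the acidic inverse quench protonates the released N,O-dimethylhydroxylamine before it can add in conjugate fashion to the new ynone.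

Step 4
Reactants: 7 dimedone, 5,5-dimethylcyclohexane-1,3-dione; 8 prenyl bromide, 1-bromo-3-methylbut-2-ene
Product: 9 5,5-dimethyl-2-(3-methylbut-2-en-1-yl)cyclohexane-1,3-dione
Conditions: 7 (1.2 equiv), KOH (1.2 equiv), H2O, 8 (1.0 equiv), 0 °C → rt; extract into aq. Na2CO3, acidify with HCl, crystallise
Reagents that add atoms: none
Why: C-alkylation of the 1,3-dione enolate (SN2 at a primary allylic bromide) is favoured in water, where hydrogen bonding shields the enolate oxygens, and the still acidic mono-C-alkylated dione can be separated from neutral O-prenyl and doubly alkylated by-products by carbonate extraction.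

Step 5
Reactants: 9 5,5-dimethyl-2-(3-methylbut-2-en-1-yl)cyclohexane-1,3-dione
Product: 10 5,5-dimethyl-2-(3-methylbut-2-en-1-yl)-3-(trimethylsilyloxy)cyclohex-2-en-1-one
Conditions: TMSCl (1.3 equiv), Et3N (1.5 equiv), THF, 0 °C → rt; filter under Ar, concentrate
Reagents that add atoms: chlorotrimethylsilane, C[Si](C)(C)Cl
Why: O-silylation of the acidic, largely enolised 1,3-dione by a hard silyl chloride under amine base should give the vinylogous silyl ester, and the symmetry of 9 means that either oxygen leads to the same compound.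

Step 6
Reactants: 10 5,5-dimethyl-2-(3-methylbut-2-en-1-yl)-3-(trimethylsilyloxy)cyclohex-2-en-1-one
Product: 12 5,5-dimethyl-2-(3-methylbut-2-en-1-yl)-1,3-bis(trimethylsilyloxy)cyclohexa-1,3-diene, via lithium cross-conjugated dienolate 11 (not isolated)
Conditions: LiN(i-Pr)2 (commercial solution, 1.15 equiv), THF, −78 °C; TMSCl (1.3 equiv), −78 °C → rt; pentane, filter, Kugelrohr distillation
Reagents that add atoms: chlorotrimethylsilane, C[Si](C)(C)Cl
Why: Kinetic enolisation of a vinylogous ester by a hindered amide base removes the α' proton next to the carbonyl and not the γ proton, and O-silylation of dienolate 11 (silyl enol ether formation) should then give the 2-silyloxy diene whose CH2–CMe2 unit is the future leaving group.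

Step 7
Reactants: 6 (4R)-4-(tert-butyldimethylsilyloxy)-5-[3,4-bis(tert-butyldimethylsilyloxy)phenyl]pent-1-yn-3-one; 12 5,5-dimethyl-2-(3-methylbut-2-en-1-yl)-1,3-bis(trimethylsilyloxy)cyclohexa-1,3-diene
Product: 14 (2R)-2-(tert-butyldimethylsilyloxy)-3-[3,4-bis(tert-butyldimethylsilyloxy)phenyl]-1-[3-(3-methylbut-2-en-1-yl)-2,4-bis(trimethylsilyloxy)phenyl]propan-1-one, via bicyclo[2.2.2]octadiene cycloadduct 13 (not isolated)
Conditions: 12 (2.5 equiv), xylenes, BHT (cat.), Ar, 110 °C then 145 °C under a slow Ar sweep; volatiles removed under vacuum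
Reagents that add atoms: none
Why: The electron-rich diene 12 and the electron-poor ynone 6 should combine in a concerted, asynchronous, normal-demand [4+2] cycloaddition to give bicyclo[2.2.2]octadiene 13, which on further heating loses its CH2–CMe2 bridge as 2-methylpropene in a retro-[4+2] step driven by aromatisation. The closest known reaction type is the Diels–Alder/Alder–Rickert benzannulation of 1,3-bis(silyloxy)cyclohexa-1,3-dienes with acetylenic ketones and esters, which gives resorcinol silyl ethers. Ring A, the only ring formed, is closed by intermolecular cycloaddition across C1'–C2' and C5'–C6' followed by cycloreversion, not by cyclisation of a tethered chain. No stereocenter is created, since the bridgehead centres of 13 are destroyed again, both bridgehead diastereomers converge on 14, and the neutral, base-free medium leaves the silyloxy-bearing C2 (R) untouched. The selectivity needed is regiochemical, and the diene secures it: its CH terminus receives electron density from both silyloxy groups (one directly, one through the diene) and so bonds to the ynone β-carbon, which places the acyl group ortho to O2' and leaves the prenyl group between the two oxygens. The gem-dimethyl group makes the competing [1,5]-hydrogen shift of the diene degenerate and supplies a good alkene leaving group, and the excess of 12 compensates for the slower reaction of a fully substituted diene.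

Step 8
Reactants: 14 (2R)-2-(tert-butyldimethylsilyloxy)-3-[3,4-bis(tert-butyldimethylsilyloxy)phenyl]-1-[3-(3-methylbut-2-en-1-yl)-2,4-bis(trimethylsilyloxy)phenyl]propan-1-one
Product: 15 (2R)-1-[2,4-dihydroxy-3-(3-methylbut-2-en-1-yl)phenyl]-3-(3,4-dihydroxyphenyl)-2-hydroxypropan-1-one (the target)
Conditions: HF·pyridine (excess), pyridine, THF, 0 °C → rt, Ar, polypropylene flask; pH 7 phosphate buffer work-up
Reagents that add atoms: none
Why: Fluoride-mediated desilylation, driven by the strength of the Si–F bond, should strip the two aryl trimethylsilyl ethers and the two aryl TBS ethers quickly and the hindered C2 silyl ether more slowly, in a pyridine-buffered medium that is neither basic enough to enolise the α-hydroxy ketone or oxidise the catechol nor acidic enough to close the prenyl group onto O2' or O4'.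

Compound list
1 | sodium danshensu, sodium (2R)-3-(3,4-dihydroxyphenyl)-2-hydroxypropanoate | [Na+].[O-]C(=O)[C@H](O)Cc1ccc(O)c(O)c1 | starting material
2 | (2R)-3-(3,4-dihydroxyphenyl)-2-hydroxy-N-methoxy-N-methylpropanamide | CON(C)C(=O)[C@H](O)Cc1ccc(O)c(O)c1 | intermediate
3 | (2R)-2-(tert-butyldimethylsilyloxy)-3-[3,4-bis(tert-butyldimethylsilyloxy)phenyl]-N-methoxy-N-methylpropanamide | CON(C)C(=O)[C@H](O[Si](C)(C)C(C)(C)C)Cc1ccc(O[Si](C)(C)C(C)(C)C)c(O[Si](C)(C)C(C)(C)C)c1 | intermediate
4 | ethynylmagnesium bromide | C#C[Mg]Br | starting material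
5 | bromomagnesium alkoxide of (4R)-4-(tert-butyldimethylsilyloxy)-5-[3,4-bis(tert-butyldimethylsilyloxy)phenyl]-3-[methoxy(methyl)amino]pent-1-yn-3-ol (hemiaminal carbon undefined) | C#CC(O[Mg]Br)(N(C)OC)[C@H](O[Si](C)(C)C(C)(C)C)Cc1ccc(O[Si](C)(C)C(C)(C)C)c(O[Si](C)(C)C(C)(C)C)c1 | intermediate
6 | (4R)-4-(tert-butyldimethylsilyloxy)-5-[3,4-bis(tert-butyldimethylsilyloxy)phenyl]pent-1-yn-3-one | C#CC(=O)[C@H](O[Si](C)(C)C(C)(C)C)Cc1ccc(O[Si](C)(C)C(C)(C)C)c(O[Si](C)(C)C(C)(C)C)c1 | intermediate
7 | dimedone, 5,5-dimethylcyclohexane-1,3-dione | CC1(C)CC(=O)CC(=O)C1 | starting material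
8 | prenyl bromide, 1-bromo-3-methylbut-2-ene | CC(C)=CCBr | starting material
9 | 5,5-dimethyl-2-(3-methylbut-2-en-1-yl)cyclohexane-1,3-dione | CC(C)=CCC1C(=O)CC(C)(C)CC1=O | intermediate
10 | 5,5-dimethyl-2-(3-methylbut-2-en-1-yl)-3-(trimethylsilyloxy)cyclohex-2-en-1-one | CC(C)=CCC1=C(O[Si](C)(C)C)CC(C)(C)CC1=O | intermediate
11 | lithium 3,3-dimethyl-6-(3-methylbut-2-en-1-yl)-5-(trimethylsilyloxy)cyclohexa-1,5-dien-1-olate | [Li]OC1=CC(C)(C)CC(O[Si](C)(C)C)=C1CC=C(C)C | intermediate
12 | 5,5-dimethyl-2-(3-methylbut-2-en-1-yl)-1,3-bis(trimethylsilyloxy)cyclohexa-1,3-diene | CC(C)=CCC1=C(O[Si](C)(C)C)CC(C)(C)C=C1O[Si](C)(C)C | intermediate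
13 | (2R)-2-(tert-butyldimethylsilyloxy)-3-[3,4-bis(tert-butyldimethylsilyloxy)phenyl]-1-[8,8-dimethyl-6-(3-methylbut-2-en-1-yl)-1,5-bis(trimethylsilyloxy)bicyclo[2.2.2]octa-2,5-dien-2-yl]propan-1-one (bridgeheads undefined, both diastereomers converge) | C[Si](C)(C)OC12CC(C)(C)C(C=C1C(=O)[C@H](O[Si](C)(C)C(C)(C)C)Cc1ccc(O[Si](C)(C)C(C)(C)C)c(O[Si](C)(C)C(C)(C)C)c1)C(O[Si](C)(C)C)=C2CC=C(C)C | intermediate
14 | (2R)-2-(tert-butyldimethylsilyloxy)-3-[3,4-bis(tert-butyldimethylsilyloxy)phenyl]-1-[3-(3-methylbut-2-en-1-yl)-2,4-bis(trimethylsilyloxy)phenyl]propan-1-one | CC(C)=CCc1c(O[Si](C)(C)C)ccc(C(=O)[C@H](O[Si](C)(C)C(C)(C)C)Cc2ccc(O[Si](C)(C)C(C)(C)C)c(O[Si](C)(C)C(C)(C)C)c2)c1O[Si](C)(C)C | intermediate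
15 | (2R)-1-[2,4-dihydroxy-3-(3-methylbut-2-en-1-yl)phenyl]-3-(3,4-dihydroxyphenyl)-2-hydroxypropan-1-one | CC(C)=CCc1c(O)ccc(C(=O)[C@H](O)Cc2ccc(O)c(O)c2)c1O | target

Total step count: 8.
Longest linear sequence: 5 steps (steps 1, 2, 3, 7, 8 from sodium danshensu; equally steps 4, 5, 6, 7, 8 from dimedone).

Steps most likely to fail

Step 7. Thermal oligomerisation of the terminal ynone, or hydrolytic loss of the silyl enol ethers, may outpace a cycloaddition that is slowed by the fully substituted diene, and the extrusion of 2-methylpropene may stall at the bicyclic stage. The fallback attaches ring A ready-made instead of building it; it sets out from Weinreb amide 3 and comes back to the route at target 15. Commercial 1,3-bis(methoxymethoxy)benzene is lithiated between its two acetal groups (n-BuLi, THF, 0 °C) and alkylated with 8 (CuI cat.) to give 1,3-bis(methoxymethoxy)-2-(3-methylbut-2-en-1-yl)benzene F1. A second directed ortho-metalation (sec-BuLi, TMEDA, THF, −78 °C) should give [2,4-bis(methoxymethoxy)-3-(3-methylbut-2-en-1-yl)phenyl]lithium F2, which is added to 3 at −78 °C to give, by Weinreb ketone synthesis, (2R)-1-[2,4-bis(methoxymethoxy)-3-(3-methylbut-2-en-1-yl)phenyl]-2-(tert-butyldimethylsilyloxy)-3-[3,4-bis(tert-butyldimethylsilyloxy)phenyl]propan-1-one F3. HF·pyridine/pyridine in THF should remove the three silyl groups to give (2R)-1-[2,4-bis(methoxymethoxy)-3-(3-methylbut-2-en-1-yl)phenyl]-3-(3,4-dihydroxyphenyl)-2-hydroxypropan-1-one F4, and dilute HCl in MeOH at rt, which suffices for aryl acetals, should then release 15.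

Step 4. Alkylation on oxygen and a second alkylation on carbon compete with the wanted mono-C-prenylation of the ambident dione enolate. The fallback replaces the SN2 alkylation by a Tsuji–Trost allylation; it sets out from dimedone 7 and comes back at 9, and it makes no compound outside the list (F0). Compound 7 (in excess) is treated with 3-methylbut-2-enyl acetate, Pd(PPh3)4 (zerovalent palladium, cat.) and DBU in THF at rt → 50 °C. Any O-prenyl enol ether is an allylic vinylogous ester that re-ionises under zerovalent palladium, so material should funnel to the C-alkylated dione, and the soft nucleophile attacks the unsubstituted terminus of the 1,1-dimethylallyl palladium complex to give the linear prenyl group.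

Step 1. Acylation of the unprotected phenolic or secondary hydroxyls by the activated acid (oligoester formation) and loss of the very polar triol amide during aqueous work-up may erode the coupling. The fallback protects first and forms the amide by ester aminolysis; it sets out from 1 and comes back at 3. Fischer esterification of 1 (HCl generated from AcCl in MeOH, 0 °C → rt) should give methyl (2R)-3-(3,4-dihydroxyphenyl)-2-hydroxypropanoate F5. Silylation (TBSCl, imidazole, DMF) then gives methyl (2R)-2-(tert-butyldimethylsilyloxy)-3-[3,4-bis(tert-butyldimethylsilyloxy)phenyl]propanoate F6, and the magnesium amide made from MeNH(OMe)·HCl and i-PrMgCl (THF, −20 → 0 °C) should convert F6 into 3 without touching the stereocenter.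

Further compounds
F1 | step 7 | 1,3-bis(methoxymethoxy)-2-(3-methylbut-2-en-1-yl)benzene | COCOc1cccc(OCOC)c1CC=C(C)C
F2 | step 7 | [2,4-bis(methoxymethoxy)-3-(3-methylbut-2-en-1-yl)phenyl]lithium | [Li]c1ccc(OCOC)c(CC=C(C)C)c1OCOC
F3 | step 7 | (2R)-1-[2,4-bis(methoxymethoxy)-3-(3-methylbut-2-en-1-yl)phenyl]-2-(tert-butyldimethylsilyloxy)-3-[3,4-bis(tert-butyldimethylsilyloxy)phenyl]propan-1-one | CC(C)=CCc1c(OCOC)ccc(C(=O)[C@H](O[Si](C)(C)C(C)(C)C)Cc2ccc(O[Si](C)(C)C(C)(C)C)c(O[Si](C)(C)C(C)(C)C)c2)c1OCOC
F4 | step 7 | (2R)-1-[2,4-bis(methoxymethoxy)-3-(3-methylbut-2-en-1-yl)phenyl]-3-(3,4-dihydroxyphenyl)-2-hydroxypropan-1-one | CC(C)=CCc1c(OCOC)ccc(C(=O)[C@H](O)Cc2ccc(O)c(O)c2)c1OCOC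
F0 | step 4 | none | none
F5 | step 1 | methyl (2R)-3-(3,4-dihydroxyphenyl)-2-hydroxypropanoate | COC(=O)[C@H](O)Cc1ccc(O)c(O)c1
F6 | step 1 | methyl (2R)-2-(tert-butyldimethylsilyloxy)-3-[3,4-bis(tert-butyldimethylsilyloxy)phenyl]propanoate | COC(=O)[C@H](O[Si](C)(C)C(C)(C)C)Cc1ccc(O[Si](C)(C)C(C)(C)C)c(O[Si](C)(C)C(C)(C)C)c1
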